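## Analysis of the target

Diplotrin B (17) is 3'-hydroxy-3,4',7,8-tetramethoxyflavone. Ring A (the benzo ring) carries methoxy groups at C7 and C8, ring C (the pyranone) carries a methoxy group at C3, and C2 bears ring B, a 3-hydroxy-4-methoxyphenyl group. The molecule is flat and has no stereocentre, so the difficulties are regiochemical and chemoselective. Ring A has three contiguous oxygens (O1 on C8a, then C8 and C7) and nothing at C5, so the pattern must be fixed by where the carbon that becomes C4 is attached to ring A. Four of the five oxygen substituents are methyl ethers and one, at C3', is a free phenol. That hydroxyl must travel protected, and no reagent that cleaves aryl methyl ethers or the C3 enol ether may be used. The pyranone is attacked at C2 by hard nucleophiles and aqueous alkali, which argues for closing ring C last and under acid. The plan rests on C4: a bare carbonyl carbon flanked by C4a of ring A and the methoxy-bearing C3. It can be supplied as carbon monoxide between an aryl electrophile and an α-methoxy ketone enolate, after which O1–C2 closes by cyclodehydration.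

## Retrosynthetic reasoning

**O1–C2.** Opening the pyranone of 17 at its enol ether bond gives the open-chain 2-methoxy-1,3-diketone 15, with a ring A phenol ortho to one carbonyl. In the forward direction this phenol adds to the ring B carbonyl to give hemiketal 16, which dehydrates to the aromatic pyranone. If both phenols are carried as methoxymethyl acetals, as in 14, the acid that unmasks them also drives the closure, so deprotection costs no separate step and ring C never meets base.

**C4a–C4 and C4–C3.** In 14 both bonds to the ring A-side carbonyl are cut together, giving aryl iodide 4, carbon monoxide 11 and α-methoxy ketone 10. This carbonyl has no substituent of its own, so it corresponds exactly to CO. The cut gives two fragments of similar size, each with one aromatic ring, and the C3 methoxy group is already in 10. Cutting C2–C3 instead would require a ring A α-methoxy ketone with a free ortho hydroxyl and the 7,8-pattern, which is harder to reach than an iodide. The forward reaction must acylate the enolate 12 at carbon, insert exactly one CO, and stop after one acylation; the last is ensured because the product is held as its enolate 13.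

**C–I of ring A.** Iodide 4 is traced to acetal 2 and then to phenol 1. The acetal oxygen that will become O1 directs lithiation to the only free position beside it, giving 3, and iodine is placed there. The protecting group thus also sets the regiochemistry, and C4a ends up next to C8a with the methoxy groups at C8 and C7.

**Aryl–carbonyl bond of ring B.** Ketone 10 is cut between ring B and its carbonyl, giving aryl bromide 6 (from phenol 5) and amide 7. The bromine in 5 is para to the methoxy group and meta to the hydroxyl, so halogen–lithium exchange to 8 fixes the 3'-oxygen/4'-methoxy pattern with no selectivity question. Amide 7 supplies C2, C3 and the C3 methoxy group, and its chelated adduct 9 prevents a second addition.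

## Alternatives that were turned down

**Alternative 1:** The C4–C4a bond of the 3'-O-tosylate A1 is cut, leading to the β-aryloxyacrylic acid A2, in which ring A is held only through its ether oxygen.
- Forward key step: in a strongly acidic dehydrating medium the acid becomes an acylium equivalent and attacks the one free position ortho to the ether oxygen, closing ring C by intramolecular Friedel–Crafts acylation.
- For: the site is the only one available and is para to the future C7 methoxy group, so regiochemistry is enforced and electronically matched. No transition metal or gas is needed. On robustness and scalability of the ring-forming event it is stronger than the chosen key step.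
- Against: A2 is a tetrasubstituted acrylic acid that must have the carboxyl cis to the aryloxy group (E). Making it (vinylic substitution on an activated α-methoxy-β-keto ester derivative by phenol 1, then saponification) takes more steps than both fragments of the chosen route together. As a vinylogous carbonate it can be protonated at the α-carbon and hydrolysed or decarboxylated in the acid before it acylates. The sulfonate that deactivates ring B must then be removed with a nucleophilic base, to which C2 of the pyranone is itself sensitive.
- Comparison: the chosen route offers convergence, a commercial two-carbon unit that already carries the C3 methoxy group, and deprotection merged with ring closure, at six steps against about eight.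

**Alternative 2:** The C3–C4 bond of the dihydroflavonol A3 is cut, leading to dialdehyde A4, which has an aromatic aldehyde on ring A and an α-aryl-α-aryloxy acetaldehyde.
- Forward key step: a thiazol-2-ylidene adds to the aromatic aldehyde, and the resulting acyl anion equivalent attacks the aliphatic aldehyde to give the trans 3-hydroxychroman-4-one A3.
- For: the step is catalytic, metal-free and mild. It sets the C3 oxygen and C4 carbonyl directly. A free 3-hydroxyl would allow late variation at O3, a point on which it is more flexible than the chosen route.
- Against: both aldehydes can take up the carbene. If the aliphatic one does, the adjacent aryloxy group is a leaving group in the carbene adduct and its expulsion would cleave the molecule; the reversed role assignment would also give a six-membered ring with hydroxyl and carbonyl transposed. A4 is highly enolisable at its doubly activated benzylic carbon. Two stereocentres are made only to be erased. Three operations follow the key step (dehydrogenation across C2–C3, methylation of O3, hydrogenolysis of the benzyl ether).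
- Comparison: the chosen route carries the correct oxidation level and the O3 methyl group from the start, and is about three steps shorter.

**Alternative 3:** C3 and its methoxy group are excised from the 3'-O-benzyl ether A5, leading to the 3-silyloxy-2-arylbenzofuran A6 and chloro(methoxy)carbene A7.
- Forward key step: A7, released from the diazirine A8, cyclopropanates C2=C3 of A6. The chloro(methoxy)cyclopropane opens with loss of chloride, assisted by the silyloxy oxygen, and loses the silyl group to give the 3-methoxypyranone.
- For: two C–C bonds and the C3 methoxy group arrive in one operation from an easily assembled five-membered precursor. From A6 onwards the end-game is as short as that of the chosen route.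
- Against: the C2=C3 bond is tetrasubstituted, part of an aromatic furan and flanked by an aryl group. A7 is a heteroatom-stabilised carbene of low electrophilicity. This ring expansion is not an established reaction type for silyloxybenzofurans, so the key step would be a new method. A8 is shock-sensitive, and a separate debenzylation is still needed.
- Comparison: the chosen key step belongs to a known reaction class, and both of its partners are two steps from commercial phenols.

Key step: step 5

Remark on the chemistry: in the key step the ketone is used as its pre-formed sodium enolate in twofold amount, so that the second equivalent of enolate, not free silylamide, deprotonates the diketone as it forms; the ketone released is recovered.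

## Route

Step 1
Reactants: 1 2,3-dimethoxyphenol
Product: 2 1,2-dimethoxy-3-(methoxymethoxy)benzene
Conditions: MOMCl, i-Pr2NEt, CH2Cl2, 0 °C to rt
Reagents that add atoms: chloromethyl methyl ether (MOMCl), COCCl
Why: O-alkylation of the phenol with a reactive α-chloro ether under amine base (acetal protection); the group installed is both the mask for O1 and the director for step 2.

Step 2
Reactants: 2 1,2-dimethoxy-3-(methoxymethoxy)benzene
Product: 4 1-iodo-3,4-dimethoxy-2-(methoxymethoxy)benzene, via aryllithium 3 (not isolated)
Conditions: n-BuLi, TMEDA, THF, 0 °C; then I2, THF, –78 °C to rt; aq. Na2S2O3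
Reagents that add atoms: iodine, II
Why: Directed ortho-metalation; the chelating methoxymethoxy group is a stronger director than a methoxy group and has only one free ortho position, so lithiation and iodinolysis should place iodine on the future C4a.

Step 3
Reactants: 5 5-bromo-2-methoxyphenol
Product: 6 4-bromo-1-methoxy-2-(methoxymethoxy)benzene
Conditions: MOMCl, i-Pr2NEt, CH2Cl2, 0 °C to rt
Reagents that add atoms: chloromethyl methyl ether (MOMCl), COCCl
Why: The same acetal protection as in step 1; the future 3'-hydroxyl is masked against the organolithium and enolate chemistry that follows.

Step 4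
Reactants: 6 4-bromo-1-methoxy-2-(methoxymethoxy)benzene; 7 N,2-dimethoxy-N-methylacetamide
Product: 10 2-methoxy-1-[4-methoxy-3-(methoxymethoxy)phenyl]ethanone, via aryllithium 8 (not isolated), via lithium hemiaminal alkoxide 9 (not isolated)
Conditions: n-BuLi, THF, –78 °C; then 7, –78 to 0 °C; aq. NH4Cl
Reagents that add atoms: none
Why: Bromine–lithium exchange at –78 °C is faster than any ring deprotonation, and the Weinreb ketone synthesis stops at the chelated adduct 9, which collapses to the ketone only on work-up.

Step 5
Reactants: 4 1-iodo-3,4-dimethoxy-2-(methoxymethoxy)benzene; 10 2-methoxy-1-[4-methoxy-3-(methoxymethoxy)phenyl]ethanone; 11 carbon monoxide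
Product: 14 1-[3,4-dimethoxy-2-(methoxymethoxy)phenyl]-2-methoxy-3-[4-methoxy-3-(methoxymethoxy)phenyl]propane-1,3-dione (racemic), via sodium enolate 12 (not isolated), via sodium diketonate 13 (not isolated)
Conditions: 10 (2 equiv), NaN(SiMe3)2 (2 equiv), THF, 0 °C; then 4 (1 equiv), Pd(dba)2 (5 mol %), dppp (5 mol %), CO (ca. 1.5 equiv, sealed two-chamber vessel), THF, 80 °C; aq. NH4Cl
Reagents that add atoms: none
Why: Zerovalent palladium from Pd(dba)2 and 1,3-bis(diphenylphosphino)propane inserts into the C–I bond of 4, and migratory insertion of CO then gives an aroyl complex of divalent palladium, forming C4a–C4; the electron-rich aryl group migrates readily and the ortho acetal disfavours direct coupling without CO. Enolate 12 replaces iodide on palladium and reductive elimination from the carbon-bound enolate forms C4–C3. The closest known reaction type is the palladium-catalysed carbonylative α-arylation of aryl alkyl ketones with aryl iodides to 1,3-diketones under these conditions. No ring is closed. The one new stereocentre, the methoxy-bearing carbon between the carbonyls, is formed without control, is epimerisable through 13 and disappears on aromatisation in step 6, so no controlling element is needed. The step needs C- rather than O-acylation (secured by reductive elimination through the carbon-bound palladium enolate), a single CO insertion (secured by the small CO charge and the chelating diphosphine), and monoacylation (secured because the second equivalent of 12 converts the acidic product at once into the unreactive diketonate 13). The position of iodine in 4 fixes the 7,8-dimethoxy pattern.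

Step 6
Reactants: 14 1-[3,4-dimethoxy-2-(methoxymethoxy)phenyl]-2-methoxy-3-[4-methoxy-3-(methoxymethoxy)phenyl]propane-1,3-dione
Product: 17 diplotrin B (3'-hydroxy-3,4',7,8-tetramethoxyflavone), via free diphenol diketone 15 (not isolated), via cyclic hemiketal 16 (not isolated)
Conditions: conc. aq. HCl, MeOH, 60 °C
Reagents that add atoms: none
Why: Acid-catalysed acetal exchange with methanol frees both phenols; the ring A phenol adds to the ring B carbonyl (6-exo-trig) and the hemiketal 16 dehydrates to the aromatic pyranone, the usual acid cyclodehydration of 2'-hydroxy-1,3-diketones to flavones; aryl methyl ethers and the C3 methoxy group are inert to these conditions.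

## Compound list

1 | 2,3-dimethoxyphenol | COc1cccc(O)c1OC | starting material
2 | 1,2-dimethoxy-3-(methoxymethoxy)benzene | COCOc1cccc(OC)c1OC | intermediate
3 | [3,4-dimethoxy-2-(methoxymethoxy)phenyl]lithium | [Li]c1ccc(OC)c(OC)c1OCOC | intermediate (not isolated)
4 | 1-iodo-3,4-dimethoxy-2-(methoxymethoxy)benzene | COCOc1c(I)ccc(OC)c1OC | intermediate
5 | 5-bromo-2-methoxyphenol | COc1ccc(Br)cc1O | starting material
6 | 4-bromo-1-methoxy-2-(methoxymethoxy)benzene | COCOc1cc(Br)ccc1OC | intermediate
7 | N,2-dimethoxy-N-methylacetamide | COCC(=O)N(C)OC | starting material
8 | [4-methoxy-3-(methoxymethoxy)phenyl]lithium | [Li]c1ccc(OC)c(OCOC)c1 | intermediate (not isolated)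
9 | lithium 2-methoxy-1-[methoxy(methyl)amino]-1-[4-methoxy-3-(methoxymethoxy)phenyl]ethan-1-olate (racemic) | COCC(O[Li])(N(C)OC)c1ccc(OC)c(OCOC)c1 | intermediate (not isolated)
10 | 2-methoxy-1-[4-methoxy-3-(methoxymethoxy)phenyl]ethanone | COCC(=O)c1ccc(OC)c(OCOC)c1 | intermediate
11 | carbon monoxide | [C-]#[O+] | starting material
12 | sodium (Z)-2-methoxy-1-[4-methoxy-3-(methoxymethoxy)phenyl]ethen-1-olate (Z expected from chelation) | [Na+].CO/C=C(\[O-])c1ccc(OC)c(OCOC)c1 | intermediate (not isolated)
13 | sodium enolate of diketone 14 (delocalised; one resonance form drawn, geometry not defined) | [Na+].COCOc1c(C([O-])=C(OC)C(=O)c2ccc(OC)c(OCOC)c2)ccc(OC)c1OC | intermediate (not isolated)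
14 | 1-[3,4-dimethoxy-2-(methoxymethoxy)phenyl]-2-methoxy-3-[4-methoxy-3-(methoxymethoxy)phenyl]propane-1,3-dione (racemic at C2, enolisable) | COCOc1c(C(=O)C(OC)C(=O)c2ccc(OC)c(OCOC)c2)ccc(OC)c1OC | intermediate
15 | 1-(2-hydroxy-3,4-dimethoxyphenyl)-3-(3-hydroxy-4-methoxyphenyl)-2-methoxypropane-1,3-dione (racemic) | COc1ccc(C(=O)C(OC)C(=O)c2ccc(OC)c(O)c2)c(O)c1OC | intermediate (not isolated)
16 | 2-hydroxy-2-(3-hydroxy-4-methoxyphenyl)-3,7,8-trimethoxychroman-4-one (mixture of diastereomers, racemic) | COc1ccc(C2(O)Oc3c(OC)c(OC)ccc3C(=O)C2OC)cc1O | intermediate (not isolated)
17 | diplotrin B, 2-(3-hydroxy-4-methoxyphenyl)-3,7,8-trimethoxy-4H-chromen-4-one | COc1ccc(-c2oc3c(OC)c(OC)ccc3c(=O)c2OC)cc1O | target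

## Step count and risk

Total: 6 steps. Longest linear sequence: 4 steps (1, 2, 5, 6 or 3, 4, 5, 6).

**Step 5 (key step).** The hindered aroyl palladium intermediate may be captured too slowly by the α-substituted enolate. The catalyst could then decompose under CO, direct arylation without CO could compete, and the enolate could be consumed by self-aldol condensation once free ketone is present. Fallback, from compound 2 and ketone 10, returning at diketone 14:
- Compound 2 would be lithiated as in step 2 and the aryllithium 3 quenched with carbon dioxide, then acidified with cold dilute HCl only to about pH 4, to give 3,4-dimethoxy-2-(methoxymethoxy)benzoic acid F1.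
- Activation with 1,1'-carbonyldiimidazole in THF should give [3,4-dimethoxy-2-(methoxymethoxy)phenyl](1H-imidazol-1-yl)methanone F2.
- F2 would be added at –78 °C to lithium (Z)-2-methoxy-1-[4-methoxy-3-(methoxymethoxy)phenyl]ethen-1-olate F3, made from 10 with LiN(SiMe3)2 and used in twofold amount so that the second equivalent acts as base. After aqueous NH4Cl this crossed Claisen acylation should deliver 14.

**Step 6.** Methanol may cleave the non-enolised 2-methoxy-1,3-diketone under acid (retro-Claisen) in competition with ring closure. The methoxymethyl cation may be captured by the electron-rich phenolic rings, or the reaction may stall at the hemiketal. Fallback, from 14, returning at 17: the acetals would be removed aprotically with ZnBr2 and 1-propanethiol in CH2Cl2 at 0 °C, the thiol scavenging the methoxymethyl group. The resulting mixture of 15 and 16 would be isolated and then dehydrated with catalytic p-toluenesulfonic acid in toluene at reflux with azeotropic removal of water, to give 17. This fallback makes no compound outside the list (F0).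

**Step 4.** The aryllithium may deprotonate the acidic methylene of amide 7, or induce loss of formaldehyde from its N-methoxy group, which would return debrominated arene instead of ketone. Fallback, from bromide 6, returning at ketone 10: magnesium insertion (Mg turnings, LiCl, THF) should give the less basic [4-methoxy-3-(methoxymethoxy)phenyl]magnesium bromide F4. Addition to methoxyacetonitrile would give the bromomagnesium salt of 2-methoxy-1-[4-methoxy-3-(methoxymethoxy)phenyl]ethan-1-imine F5. Hydrolysis in cold aqueous citric acid buffer (about pH 4) should then release 10 without loss of the acetal.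

**Step 2.** Metalation may occur in part next to the terminal methoxy group instead of next to the acetal, or may be incomplete, giving a regioisomeric iodide that is hard to separate. Fallback, from phenol 1, returning at iodide 4:
- Phenol 1 would be converted with diethylcarbamoyl chloride and K2CO3 into 2,3-dimethoxyphenyl N,N-diethylcarbamate F6, whose carbamate is a far stronger director.
- Lithiation with s-BuLi and TMEDA at –78 °C (kept cold to avoid acyl migration) and iodine quench should give 6-iodo-2,3-dimethoxyphenyl N,N-diethylcarbamate F7.
- Hydrolysis with NaOH in aqueous ethanol at reflux should give 6-iodo-2,3-dimethoxyphenol F8, and protection as in step 1 would give 4.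

## Further compounds

F1 | step 5 | 3,4-dimethoxy-2-(methoxymethoxy)benzoic acid | COCOc1c(C(=O)O)ccc(OC)c1OC
F2 | step 5 | [3,4-dimethoxy-2-(methoxymethoxy)phenyl](1H-imidazol-1-yl)methanone | COCOc1c(C(=O)n2ccnc2)ccc(OC)c1OC
F3 | step 5 | lithium (Z)-2-methoxy-1-[4-methoxy-3-(methoxymethoxy)phenyl]ethen-1-olate | [Li+].CO/C=C(\[O-])c1ccc(OC)c(OCOC)c1
F0 | step 6 | none | none
F4 | step 4 | [4-methoxy-3-(methoxymethoxy)phenyl]magnesium bromide | COCOc1cc([Mg]Br)ccc1OC
F5 | step 4 | bromomagnesium salt of 2-methoxy-1-[4-methoxy-3-(methoxymethoxy)phenyl]ethan-1-imine | COCC(=N[Mg]Br)c1ccc(OC)c(OCOC)c1
F6 | step 2 | 2,3-dimethoxyphenyl N,N-diethylcarbamate | CCN(CC)C(=O)Oc1cccc(OC)c1OC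
F7 | step 2 | 6-iodo-2,3-dimethoxyphenyl N,N-diethylcarbamate | CCN(CC)C(=O)Oc1c(I)ccc(OC)c1OC
F8 | step 2 | 6-iodo-2,3-dimethoxyphenol | COc1ccc(I)c(O)c1OC
A1 | alternative 1 | 3'-O-tosyl diplotrin B, 2-methoxy-5-(3,7,8-trimethoxy-4-oxo-4H-chromen-2-yl)phenyl 4-methylbenzenesulfonate | COc1ccc(-c2oc3c(OC)c(OC)ccc3c(=O)c2OC)cc1OS(=O)(=O)c1ccc(C)cc1
A2 | alternative 1 | (E)-3-(2,3-dimethoxyphenoxy)-2-methoxy-3-[4-methoxy-3-(tosyloxy)phenyl]prop-2-enoic acid | OC(=O)/C(OC)=C(\Oc1cccc(OC)c1OC)c1ccc(OC)c(OS(=O)(=O)c2ccc(C)cc2)c1
A3 | alternative 2 | rac-(2R,3R)-2-[3-(benzyloxy)-4-methoxyphenyl]-3-hydroxy-7,8-dimethoxychroman-4-one (trans; one enantiomer drawn) | COc1ccc2C(=O)[C@H](O)[C@@H](c3ccc(OC)c(OCc4ccccc4)c3)Oc2c1OC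
A4 | alternative 2 | rac-2-{1-[3-(benzyloxy)-4-methoxyphenyl]-2-oxoethoxy}-3,4-dimethoxybenzaldehyde | COc1ccc(C=O)c(OC(C=O)c2ccc(OC)c(OCc3ccccc3)c2)c1OC
A5 | alternative 3 | 3'-O-benzyl diplotrin B, 2-[3-(benzyloxy)-4-methoxyphenyl]-3,7,8-trimethoxy-4H-chromen-4-one | COc1ccc(-c2oc3c(OC)c(OC)ccc3c(=O)c2OC)cc1OCc1ccccc1
A6 | alternative 3 | {2-[3-(benzyloxy)-4-methoxyphenyl]-6,7-dimethoxy-1-benzofuran-3-yl}oxy(tert-butyl)dimethylsilane | COc1ccc2c(O[Si](C)(C)C(C)(C)C)c(-c3ccc(OC)c(OCc4ccccc4)c3)oc2c1OC
A7 | alternative 3 | chloro(methoxy)carbene | CO[C]Cl
A8 | alternative 3 | 3-chloro-3-methoxy-3H-diazirine | COC1(Cl)N=N1
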